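Ring C is cut at the O1–C8a bond: without O1, ring C is the five-membered ring of a 1-indanone fused to ring A, and its C3 is the C4 stereocentre carrying ring D. A Baeyer–Villiger oxidation puts O1 back between the carbonyl carbon and the ring A carbon in one operation, expanding the carbocycle to the dihydrocoumarin (ring C at the lactone level) with C4 untouched. Its substrate is the (R)-6-benzyloxy-3-arylindan-1-one, made by asymmetric reductive Heck cyclisation, in which ring D carries three benzyl ethers and one bromine. The bromine tempers ring D towards the peracid and later marks the site of the acyl chain.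

Key step: step 6

Remark: rotation about the bond from C4 to ring D is taken to be fast at room temperature, so the two unsubstituted positions of ring D are equivalent and monobromide 7 is one compound.
Remark: the sense of induction in step 4 cannot be read from the ligand name; the ligand antipode is fixed by a trial run so that (R)-6 results.
Remark: 12 is written as the open keto-phenol, the ring-chain tautomer of the 2-hydroxyflavan hemiketal.
Remark: the acyl chain is attached after the oxidation because a ketone on ring D would itself be oxidised by the peracid.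

Step 1
Reactants: 1 2,4,6-trihydroxybenzaldehyde
Product: 2 2,4,6-tris(benzyloxy)benzaldehyde
Conditions: BnBr (3.5 equiv), K2CO3, DMF, 60 °C
Reagents that add atoms: benzyl bromide, BrCc1ccccc1
Why: Williamson ether synthesis on the three phenols, where the formyl group lowers the ring nucleophilicity so that O-benzylation should prevail over C-benzylation.

Step 2
Reactants: 3 1-[3-(benzyloxy)phenyl]ethan-1-one
Product: 4 1-[5-(benzyloxy)-2-bromophenyl]ethan-1-one
Conditions: NBS (1.05 equiv), MeCN, rt, dark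
Reagents that add atoms: N-bromosuccinimide, O=C1CCC(=O)N1Br
Why: Electrophilic aromatic bromination, which for 3-alkoxyacetophenones in a polar solvent should go para to the alkoxy group and so place bromine ortho to the acetyl group.

Step 3
Reactants: 2 2,4,6-tris(benzyloxy)benzaldehyde; 4 1-[5-(benzyloxy)-2-bromophenyl]ethan-1-one
Product: 5 (E)-1-[5-(benzyloxy)-2-bromophenyl]-3-[2,4,6-tris(benzyloxy)phenyl]prop-2-en-1-one
Conditions: KOH, EtOH/THF, rt
Reagents that add atoms: none
Why: Claisen–Schmidt condensation of the methyl ketone enolate with the non-enolisable aldehyde, followed by dehydration, should give the (E)-chalcone.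

Step 4
Reactants: 5 (E)-1-[5-(benzyloxy)-2-bromophenyl]-3-[2,4,6-tris(benzyloxy)phenyl]prop-2-en-1-one
Product: 6 (3R)-6-(benzyloxy)-3-[2,4,6-tris(benzyloxy)phenyl]indan-1-one
Conditions: Pd(OAc)2 (5 mol %), (R)-3,5-Xyl-MeO-BIPHEP (6 mol %), HCO2Na, DMF/ethylene glycol, 80 °C
Reagents that add atoms: none
Why: Asymmetric reductive Heck cyclisation, in which zerovalent palladium inserts into the C–Br bond, the ring A carbon adds to the enone β-carbon inside the chiral bisphosphine pocket (catalyst control sets C3) and formate supplies the hydride that frees the ketone.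

Step 5
Reactants: 6 (3R)-6-(benzyloxy)-3-[2,4,6-tris(benzyloxy)phenyl]indan-1-one
Product: 7 (3R)-6-(benzyloxy)-3-[3-bromo-2,4,6-tris(benzyloxy)phenyl]indan-1-one
Conditions: NBS (1.0 equiv), CH2Cl2/MeCN, –20 to 0 °C, dark
Reagents that add atoms: N-bromosuccinimide, O=C1CCC(=O)N1Br
Why: Electrophilic aromatic bromination that should touch only the trialkoxy ring D, since ring A is deactivated by the ketone and the first bromine slows a second substitution.

Step 6
Reactants: 7 (3R)-6-(benzyloxy)-3-[3-bromo-2,4,6-tris(benzyloxy)phenyl]indan-1-one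
Product: 9 (4R)-7-(benzyloxy)-4-[3-bromo-2,4,6-tris(benzyloxy)phenyl]chroman-2-one, via Criegee adduct 8 (not isolated)
Conditions: mCPBA (3 equiv), NaHCO3, CH2Cl2, 0 °C to rt, dark
Reagents that add atoms: 3-chloroperbenzoic acid, O=C(OO)c1cccc(Cl)c1
Why: Baeyer–Villiger oxidation: the peracid adds to the C1 carbonyl to give Criegee adduct 8, and the ring A carbon C7a, antiperiplanar to the breaking O–O bond, shifts from C1 to oxygen as 3-chlorobenzoate leaves, which creates the O1–C8a bond. The closest known reaction type is the peracid oxidation of 1-indanones, 3-aryl examples included, to 3,4-dihydrocoumarins. Ring C (lactone level) is not closed by a cyclisation but arises by one-atom ring expansion of the five-membered carbocycle through this 1,2-shift from carbon to oxygen. No stereocentre is formed; C3 of the indanone, which is β to the carbonyl and cannot epimerise by enolisation, becomes C4 of the lactone with its R configuration unchanged. The step needs migration of the aryl carbon in preference to the C2 methylene, which should be secured because an sp2 aryl carbon carries the developing positive charge far better than a primary alkyl carbon, even without resonance help from the meta benzyloxy group. It also needs the peracid to spare ring D, which the bromine (electron withdrawal and one free position fewer), the two benzyloxy groups flanking the last free position, the bicarbonate buffer and the exclusion of light are meant to secure.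

Step 7
Reactants: 9 (4R)-7-(benzyloxy)-4-[3-bromo-2,4,6-tris(benzyloxy)phenyl]chroman-2-one; 10 1-(benzyloxy)-4-bromobenzene
Product: 12 (3R)-3-[4-(benzyloxy)-2-hydroxyphenyl]-1-[4-(benzyloxy)phenyl]-3-[3-bromo-2,4,6-tris(benzyloxy)phenyl]propan-1-one (open form of the 2-hydroxyflavan hemiketal), via 4-(benzyloxy)phenyllithium 11 (not isolated)
Conditions: 10, n-BuLi (0.98 equiv to 10), THF, –78 °C; the solution of 11 (1.1 equiv) added to 9, THF, –78 °C; AcOH, –78 °C
Reagents that add atoms: none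
Why: Bromine–lithium exchange followed by acyl substitution at the lactone carbonyl, where the adduct should persist at –78 °C as the lithium salt of the hemiketal form of 12 so that only one aryl group enters, and the hindered ring D bromide should exchange far more slowly than the aryl ester reacts.

Step 8
Reactants: 12 (3R)-3-[4-(benzyloxy)-2-hydroxyphenyl]-1-[4-(benzyloxy)phenyl]-3-[3-bromo-2,4,6-tris(benzyloxy)phenyl]propan-1-one
Product: 14 (2R,4R)-7-(benzyloxy)-2-[4-(benzyloxy)phenyl]-4-[3-bromo-2,4,6-tris(benzyloxy)phenyl]chroman, via oxocarbenium ion 13 (not isolated)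
Conditions: Et3SiH (3 equiv), BF3·OEt2 (2 equiv), CH2Cl2, –78 to –30 °C
Reagents that add atoms: none
Why: Reductive cyclisation by ionic hydrogenation, in which BF3 closes the keto-phenol to its hemiketal and ionises it to 13, and the silane should deliver hydride to C2 on the face away from ring D at C4 (substrate control), leaving the C2 aryl group cis to ring D (2R).

Step 9
Reactants: 15 9-phenylnonanoic acid
Product: 17 N-methoxy-N-methyl-9-phenylnonanamide, via acyl imidazole 16 (not isolated)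
Conditions: CDI, CH2Cl2, rt; then MeNHOMe·HCl, rt
Reagents that add atoms: N,O-dimethylhydroxylamine hydrochloride, CNOC.Cl
Why: Carboxyl activation as the acyl imidazole followed by aminolysis is a standard Weinreb amide formation.

Step 10
Reactants: 14 (2R,4R)-7-(benzyloxy)-2-[4-(benzyloxy)phenyl]-4-[3-bromo-2,4,6-tris(benzyloxy)phenyl]chroman; 17 N-methoxy-N-methyl-9-phenylnonanamide
Product: 19 1-{2,4,6-tris(benzyloxy)-3-[(2R,4R)-7-(benzyloxy)-2-[4-(benzyloxy)phenyl]chroman-4-yl]phenyl}-9-phenylnonan-1-one, via ring D aryllithium 18 (not isolated)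
Conditions: n-BuLi (1.05 equiv), THF, –78 °C; then 17 (1.5 equiv), –78 to 0 °C; AcOH
Reagents that add atoms: none
Why: Bromine–lithium exchange followed by Weinreb ketone synthesis, where exchange at –78 °C should outrun deprotonation of the benzylic positions and the N-methoxy-N-methyl amide accepts only one aryllithium, so the acyl chain enters ring D exactly where the bromine stood.

Step 11
Reactants: 19 1-{2,4,6-tris(benzyloxy)-3-[(2R,4R)-7-(benzyloxy)-2-[4-(benzyloxy)phenyl]chroman-4-yl]phenyl}-9-phenylnonan-1-one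
Product: 20 1-{2,4,6-trihydroxy-3-[(2R,4R)-7-hydroxy-2-(4-hydroxyphenyl)chroman-4-yl]phenyl}-9-phenylnonan-1-one (CNP0175574.1)
Conditions: H2 (1 atm), 10% Pd/C, EtOAc/MeOH, rt
Reagents that add atoms: none
Why: Hydrogenolysis of the five benzyl aryl ethers under mild conditions, which should leave the hydrogen-bonded acylphloroglucinol ketone, the flavan C2–O1 bond and both stereocentres alone.

Compound list
1 | 2,4,6-trihydroxybenzaldehyde | O=Cc1c(O)cc(O)cc1O | starting material
2 | 2,4,6-tris(benzyloxy)benzaldehyde | O=Cc1c(OCc2ccccc2)cc(OCc2ccccc2)cc1OCc1ccccc1 | intermediate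
3 | 1-[3-(benzyloxy)phenyl]ethan-1-one | CC(=O)c1cccc(OCc2ccccc2)c1 | starting material
4 | 1-[5-(benzyloxy)-2-bromophenyl]ethan-1-one | CC(=O)c1cc(OCc2ccccc2)ccc1Br | intermediate
5 | (E)-1-[5-(benzyloxy)-2-bromophenyl]-3-[2,4,6-tris(benzyloxy)phenyl]prop-2-en-1-one | O=C(/C=C/c1c(OCc2ccccc2)cc(OCc2ccccc2)cc1OCc1ccccc1)c1cc(OCc2ccccc2)ccc1Br | intermediate
6 | (3R)-6-(benzyloxy)-3-[2,4,6-tris(benzyloxy)phenyl]indan-1-one | O=C1C[C@@H](c2c(OCc3ccccc3)cc(OCc3ccccc3)cc2OCc2ccccc2)c2ccc(OCc3ccccc3)cc21 | intermediate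
7 | (3R)-6-(benzyloxy)-3-[3-bromo-2,4,6-tris(benzyloxy)phenyl]indan-1-one | O=C1C[C@@H](c2c(OCc3ccccc3)cc(OCc3ccccc3)c(Br)c2OCc2ccccc2)c2ccc(OCc3ccccc3)cc21 | intermediate
8 | (3R)-6-(benzyloxy)-3-[3-bromo-2,4,6-tris(benzyloxy)phenyl]-1-hydroxyindan-1-yl 3-chloroperbenzoate (Criegee adduct, C1 epimers) | OC1(OOC(=O)c2cccc(Cl)c2)C[C@@H](c2c(OCc3ccccc3)cc(OCc3ccccc3)c(Br)c2OCc2ccccc2)c2ccc(OCc3ccccc3)cc21 | intermediate (not isolated)
9 | (4R)-7-(benzyloxy)-4-[3-bromo-2,4,6-tris(benzyloxy)phenyl]chroman-2-one | O=C1C[C@@H](c2c(OCc3ccccc3)cc(OCc3ccccc3)c(Br)c2OCc2ccccc2)c2ccc(OCc3ccccc3)cc2O1 | intermediate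
10 | 1-(benzyloxy)-4-bromobenzene | Brc1ccc(OCc2ccccc2)cc1 | starting material
11 | 4-(benzyloxy)phenyllithium | [Li]c1ccc(OCc2ccccc2)cc1 | intermediate (not isolated)
12 | (3R)-3-[4-(benzyloxy)-2-hydroxyphenyl]-1-[4-(benzyloxy)phenyl]-3-[3-bromo-2,4,6-tris(benzyloxy)phenyl]propan-1-one | O=C(C[C@@H](c1c(OCc2ccccc2)cc(OCc2ccccc2)c(Br)c1OCc1ccccc1)c1ccc(OCc2ccccc2)cc1O)c1ccc(OCc2ccccc2)cc1 | intermediate
13 | (4R)-7-(benzyloxy)-2-[4-(benzyloxy)phenyl]-4-[3-bromo-2,4,6-tris(benzyloxy)phenyl]-3,4-dihydrochromenylium (cyclic oxocarbenium ion) | Brc1c(OCc2ccccc2)cc(OCc2ccccc2)c([C@@H]2CC(c3ccc(OCc4ccccc4)cc3)=[O+]c3cc(OCc4ccccc4)ccc32)c1OCc1ccccc1 | intermediate (not isolated)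
14 | (2R,4R)-7-(benzyloxy)-2-[4-(benzyloxy)phenyl]-4-[3-bromo-2,4,6-tris(benzyloxy)phenyl]chroman | Brc1c(OCc2ccccc2)cc(OCc2ccccc2)c([C@@H]2C[C@H](c3ccc(OCc4ccccc4)cc3)Oc3cc(OCc4ccccc4)ccc32)c1OCc1ccccc1 | intermediate
15 | 9-phenylnonanoic acid | O=C(O)CCCCCCCCc1ccccc1 | starting material
16 | 1-(1H-imidazol-1-yl)-9-phenylnonan-1-one (acyl imidazole) | O=C(CCCCCCCCc1ccccc1)n1ccnc1 | intermediate (not isolated)
17 | N-methoxy-N-methyl-9-phenylnonanamide | CON(C)C(=O)CCCCCCCCc1ccccc1 | intermediate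
18 | {2,4,6-tris(benzyloxy)-3-[(2R,4R)-7-(benzyloxy)-2-[4-(benzyloxy)phenyl]chroman-4-yl]phenyl}lithium | [Li]c1c(OCc2ccccc2)cc(OCc2ccccc2)c([C@@H]2C[C@H](c3ccc(OCc4ccccc4)cc3)Oc3cc(OCc4ccccc4)ccc32)c1OCc1ccccc1 | intermediate (not isolated)
19 | 1-{2,4,6-tris(benzyloxy)-3-[(2R,4R)-7-(benzyloxy)-2-[4-(benzyloxy)phenyl]chroman-4-yl]phenyl}-9-phenylnonan-1-one | O=C(CCCCCCCCc1ccccc1)c1c(OCc2ccccc2)cc(OCc2ccccc2)c([C@@H]2C[C@H](c3ccc(OCc4ccccc4)cc3)Oc3cc(OCc4ccccc4)ccc32)c1OCc1ccccc1 | intermediate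
20 | 1-{2,4,6-trihydroxy-3-[(2R,4R)-7-hydroxy-2-(4-hydroxyphenyl)chroman-4-yl]phenyl}-9-phenylnonan-1-one | O=C(CCCCCCCCc1ccccc1)c1c(O)cc(O)c([C@@H]2C[C@H](c3ccc(O)cc3)Oc3cc(O)ccc32)c1O | target

Total step count: 11. Longest linear sequence: 9 steps (steps 1, 3, 4, 5, 6, 7, 8, 10, 11; steps 2 and 9 feed in from the side).

Steps most likely to fail

Step 6. The peracid may attack the one unsubstituted, oxygen-flanked position of ring D faster than it inserts oxygen at the sluggish conjugated ketone. The fallback sets out from 6 and blocks ring D completely. NBS (2.1 equiv) should give (3R)-6-(benzyloxy)-3-[3,5-dibromo-2,4,6-tris(benzyloxy)phenyl]indan-1-one F1, whose ring D has no free position. The same buffered peracid oxidation, through its Criegee adduct F2, should give (4R)-7-(benzyloxy)-4-[3,5-dibromo-2,4,6-tris(benzyloxy)phenyl]chroman-2-one F3. Addition of 11 at –78 °C should give (3R)-3-[4-(benzyloxy)-2-hydroxyphenyl]-1-[4-(benzyloxy)phenyl]-3-[3,5-dibromo-2,4,6-tris(benzyloxy)phenyl]propan-1-one F4. Et3SiH/BF3·OEt2, through the cyclic oxocarbenium ion F5, should give (2R,4R)-7-(benzyloxy)-2-[4-(benzyloxy)phenyl]-4-[3,5-dibromo-2,4,6-tris(benzyloxy)phenyl]chroman F6. A single bromine–lithium exchange (1.0 equiv n-BuLi, THF, –78 °C) should give the monolithiated ring D aryllithium F7, which is acylated with 17 to 1-{3-bromo-2,4,6-tris(benzyloxy)-5-[(2R,4R)-7-(benzyloxy)-2-[4-(benzyloxy)phenyl]chroman-4-yl]phenyl}-9-phenylnonan-1-one F8. Hydrogenation over 10% Pd/C with NaOAc as acid scavenger should cleave the five benzyl ethers and the remaining C–Br bond together, and the fallback comes back to the route at 20.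

Step 4. The aryl transfer to the β-carbon, which bears the doubly ortho-substituted ring D, may proceed with poor facial discrimination, or the C–Br bond may be reduced before the ring closes. The fallback sets out from 6 of insufficient enantiomeric purity (or from racemic 6 made from 5 with PPh3 as ligand) and sets the stereocentre by C–H instead of C–C bond formation. Dehydrogenation with DDQ in dioxane at 80 °C should give 6-(benzyloxy)-3-[2,4,6-tris(benzyloxy)phenyl]-1H-inden-1-one F9. Asymmetric conjugate reduction with copper hydride (Cu(OAc)2·H2O, DTBM-SEGPHOS antipode chosen by trial, PMHS, t-BuOH, toluene, 0 °C to rt) should then return to the route at 6.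

Step 8. Hydride may be delivered to the face syn to ring D (trans flavan), or the newly formed benzylic C2–O1 bond may ionise again and be reduced with ring opening. The fallback sets out from 12 and sets C2 by reagent control. Corey–Bakshi–Shibata reduction of the aryl ketone ((R)-Me-CBS oxazaborolidine, BH3·SMe2 in excess, THF, –20 °C; the antipode expected to give the 1S alcohol) should give (1S,3R)-3-[4-(benzyloxy)-2-hydroxyphenyl]-1-[4-(benzyloxy)phenyl]-3-[3-bromo-2,4,6-tris(benzyloxy)phenyl]propan-1-ol F10. Mitsunobu ring closure of the phenol onto the carbinol carbon (PPh3, DIAD, THF, 0 °C) with inversion should then return to the route at 14.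

Further compounds
F1 | step 6 | (3R)-6-(benzyloxy)-3-[3,5-dibromo-2,4,6-tris(benzyloxy)phenyl]indan-1-one | O=C1C[C@@H](c2c(OCc3ccccc3)c(Br)c(OCc3ccccc3)c(Br)c2OCc2ccccc2)c2ccc(OCc3ccccc3)cc21
F2 | step 6 | (3R)-6-(benzyloxy)-3-[3,5-dibromo-2,4,6-tris(benzyloxy)phenyl]-1-hydroxyindan-1-yl 3-chloroperbenzoate (Criegee adduct) | OC1(OOC(=O)c2cccc(Cl)c2)C[C@@H](c2c(OCc3ccccc3)c(Br)c(OCc3ccccc3)c(Br)c2OCc2ccccc2)c2ccc(OCc3ccccc3)cc21
F3 | step 6 | (4R)-7-(benzyloxy)-4-[3,5-dibromo-2,4,6-tris(benzyloxy)phenyl]chroman-2-one | O=C1C[C@@H](c2c(OCc3ccccc3)c(Br)c(OCc3ccccc3)c(Br)c2OCc2ccccc2)c2ccc(OCc3ccccc3)cc2O1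
F4 | step 6 | (3R)-3-[4-(benzyloxy)-2-hydroxyphenyl]-1-[4-(benzyloxy)phenyl]-3-[3,5-dibromo-2,4,6-tris(benzyloxy)phenyl]propan-1-one | O=C(C[C@@H](c1c(OCc2ccccc2)c(Br)c(OCc2ccccc2)c(Br)c1OCc1ccccc1)c1ccc(OCc2ccccc2)cc1O)c1ccc(OCc2ccccc2)cc1
F5 | step 6 | (4R)-7-(benzyloxy)-2-[4-(benzyloxy)phenyl]-4-[3,5-dibromo-2,4,6-tris(benzyloxy)phenyl]-3,4-dihydrochromenylium (cyclic oxocarbenium ion) | Brc1c(OCc2ccccc2)c(Br)c(OCc2ccccc2)c([C@@H]2CC(c3ccc(OCc4ccccc4)cc3)=[O+]c3cc(OCc4ccccc4)ccc32)c1OCc1ccccc1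
F6 | step 6 | (2R,4R)-7-(benzyloxy)-2-[4-(benzyloxy)phenyl]-4-[3,5-dibromo-2,4,6-tris(benzyloxy)phenyl]chroman | Brc1c(OCc2ccccc2)c(Br)c(OCc2ccccc2)c([C@@H]2C[C@H](c3ccc(OCc4ccccc4)cc3)Oc3cc(OCc4ccccc4)ccc32)c1OCc1ccccc1
F7 | step 6 | {3-bromo-2,4,6-tris(benzyloxy)-5-[(2R,4R)-7-(benzyloxy)-2-[4-(benzyloxy)phenyl]chroman-4-yl]phenyl}lithium | [Li]c1c(OCc2ccccc2)c(Br)c(OCc2ccccc2)c([C@@H]2C[C@H](c3ccc(OCc4ccccc4)cc3)Oc3cc(OCc4ccccc4)ccc32)c1OCc1ccccc1
F8 | step 6 | 1-{3-bromo-2,4,6-tris(benzyloxy)-5-[(2R,4R)-7-(benzyloxy)-2-[4-(benzyloxy)phenyl]chroman-4-yl]phenyl}-9-phenylnonan-1-one | O=C(CCCCCCCCc1ccccc1)c1c(OCc2ccccc2)c(Br)c(OCc2ccccc2)c([C@@H]2C[C@H](c3ccc(OCc4ccccc4)cc3)Oc3cc(OCc4ccccc4)ccc32)c1OCc1ccccc1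
F9 | step 4 | 6-(benzyloxy)-3-[2,4,6-tris(benzyloxy)phenyl]-1H-inden-1-one | O=C1C=C(c2c(OCc3ccccc3)cc(OCc3ccccc3)cc2OCc2ccccc2)c2ccc(OCc3ccccc3)cc21
F10 | step 8 | (1S,3R)-3-[4-(benzyloxy)-2-hydroxyphenyl]-1-[4-(benzyloxy)phenyl]-3-[3-bromo-2,4,6-tris(benzyloxy)phenyl]propan-1-ol | O[C@@H](C[C@@H](c1c(OCc2ccccc2)cc(OCc2ccccc2)c(Br)c1OCc1ccccc1)c1ccc(OCc2ccccc2)cc1O)c1ccc(OCc2ccccc2)cc1
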